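Everything rests on cutting two neighbouring bonds of ring A: the bond from C1 to the ketone carbon and the bond from C2 to the CH2 of the ethyl group. In ring A (the ethyl-bearing resorcinol ring) the acyl-bearing C1 lies between the oxygenated C6 and the ethyl-bearing C2, which is the substitution pattern a 3-alkoxyaryne delivers when it inserts into the C(=O)–CH2 bond of a beta-ketoester. One fluoride-triggered operation thus joins rings A and B through the crowded ketone and installs an acetate arm holding both ethyl carbons. Its precursors are a 3,5-dimethoxy ortho-silylaryl triflate and a ring B aroylacetate whose bromide later receives pyranone ring C.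

Key step: step 5

Remark: the target has no stereocentre; the centres in transient intermediates 10 and 13 are uncontrolled and vanish in the same flask, so their SMILES carry no configuration (ring A = 2-ethyl-4,6-dihydroxyphenyl with C1 on the ketone, ring B = the 2-hydroxy-6-substituted phenyl ring, ring C = the 4-hydroxy-2-pyranone).

Step 1
Reactants: 1 3,5-dimethoxyphenol
Product: 2 2-bromo-3,5-dimethoxyphenol
Conditions: NBS (1.0 equiv), CH2Cl2, −78 °C → rt
Reagents that add atoms: N-bromosuccinimide, O=C1CCC(=O)N1Br
Why: Electrophilic aromatic bromination, in which the free phenol should steer NBS at low temperature to its ortho position C2 (also para to one methoxy group), the minor 4-bromo isomer being removed by chromatography.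

Step 2
Reactants: 2 2-bromo-3,5-dimethoxyphenol
Product: 3 (2-bromo-3,5-dimethoxyphenoxy)trimethylsilane
Conditions: HN(SiMe3)2, THF, 70 °C; evaporate
Reagents that add atoms: hexamethyldisilazane, C[Si](C)(C)N[Si](C)(C)C
Why: O-Silylation of a phenol with a silazane, driven by loss of ammonia, should give a silyl ether clean enough to use after evaporation.

Step 3
Reactants: 3 (2-bromo-3,5-dimethoxyphenoxy)trimethylsilane
Product: 6 3,5-dimethoxy-2-(trimethylsilyl)phenyl trifluoromethanesulfonate, via aryllithium 4 (not isolated), via lithium phenoxide 5 (not isolated)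
Conditions: n-BuLi, THF, −100 °C → −78 °C; then Tf2O, −100 °C → rt
Reagents that add atoms: trifluoromethanesulfonic anhydride, FC(F)(F)S(=O)(=O)OS(=O)(=O)C(F)(F)F
Why: Bromine–lithium exchange gives the ortho-lithio aryl silyl ether, which undergoes the anionic 1,3 O-to-C silyl shift (retro-Brook rearrangement), and the lithium phenoxide so released is O-sulfonylated by Tf2O, the standard entry to ortho-silylaryl triflates.

Step 4
Reactants: 7 2-bromo-6-methoxybenzoic acid; 8 potassium methyl malonate
Product: 11 methyl 3-(2-bromo-6-methoxyphenyl)-3-oxopropanoate, via acid chloride 9 (not isolated), via acylmalonate 10 (not isolated)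
Conditions: (COCl)2, DMF (cat.), CH2Cl2, rt; evaporate; then 8, MgCl2, Et3N, MeCN, 0 °C → rt; aq. HCl
Reagents that add atoms: none
Why: Acid chloride formation followed by decarboxylative Claisen condensation with the magnesium enolate of the malonate half-ester (Masamune-type C-acylation) should give the beta-ketoester, the acid chloride being preferred to an imidazolide because the acyl carbon is flanked by two ortho substituents.

Step 5
Reactants: 6 3,5-dimethoxy-2-(trimethylsilyl)phenyl trifluoromethanesulfonate; 11 methyl 3-(2-bromo-6-methoxyphenyl)-3-oxopropanoate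
Product: 14 methyl 2-[2-(2-bromo-6-methoxybenzoyl)-3,5-dimethoxyphenyl]acetate, via 3,5-dimethoxybenzyne 12 (not isolated), via benzocyclobutenoxide 13 (not isolated)
Conditions: CsF (2.5 equiv), 6 (1.25 equiv), dry MeCN, 80 °C
Reagents that add atoms: none
Why: Fluoride attacks silicon of 6 and triflate departs to give 3,5-dimethoxybenzyne 12; the cesium enolate of 11 adds through its alpha carbon to the aryne, the aryl anion so produced attacks the adjacent ketone to form benzocyclobutenoxide 13, and this strained alkoxide fragments, handing the aroyl group to ring A and leaving an ester enolate that is protonated to 14. The closest known reaction type is the fluoride-induced acyl-alkylation of ortho-silylaryl triflate-derived arynes with beta-ketoesters, which is established for 3-alkoxyarynes and for aroylacetates. No ring of the product is closed: the four-membered ring of 13 arises by 4-exo-trig attack of the aryl anion on the carbonyl group and is opened again in the same flask, and no stereocentre survives. The selectivity required is regiochemical and is secured by the methoxy group flanking the triple bond, whose inductive pull and the aryne distortion it induces send the enolate carbon to the distal aryne carbon and place the negative charge, and hence the migrating acyl group, on the carbon next to oxygen. Closure onto the doubly ortho-substituted ketone must also outrun protonation of the aryl anion, which dry MeCN, excess CsF and a small excess of 6 should favour; the crowded ketone is thus assembled by an internal acyl transfer, sidestepping any bimolecular acylation at a carbonyl flanked by two ortho groups.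

Step 6
Reactants: 14 methyl 2-[2-(2-bromo-6-methoxybenzoyl)-3,5-dimethoxyphenyl]acetate
Product: 15 2-[2-(2-bromo-6-methoxybenzoyl)-3,5-dimethoxyphenyl]acetic acid
Conditions: LiOH, THF/H2O, rt; then aq. HCl
Reagents that add atoms: lithium hydroxide, [Li+].[OH-]
Why: Ester saponification, the methyl ester being the only hydrolysable group and the diaryl ketone being non-enolisable and shielded by four ortho substituents.

Step 7
Reactants: 15 2-[2-(2-bromo-6-methoxybenzoyl)-3,5-dimethoxyphenyl]acetic acid
Product: 16 (2-bromo-6-methoxyphenyl)[2-(2-hydroxyethyl)-4,6-dimethoxyphenyl]methanone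
Conditions: BH3·SMe2, THF, 0 °C → rt; MeOH quench
Reagents that add atoms: none
Why: Chemoselective borane reduction, since BH3 reduces a carboxylic acid through its acyloxyborane much faster than a ketone and this diaryl ketone is additionally blocked by four ortho substituents, so only the acid should go to the primary alcohol.

Step 8
Reactants: 16 (2-bromo-6-methoxyphenyl)[2-(2-hydroxyethyl)-4,6-dimethoxyphenyl]methanone
Product: 17 (2-bromo-6-methoxyphenyl)[2-(2-iodoethyl)-4,6-dimethoxyphenyl]methanone
Conditions: I2, PPh3, imidazole, CH2Cl2, 0 °C → rt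
Reagents that add atoms: iodine, II
Why: Appel-type iodination, in which the primary alcohol is activated as an alkoxyphosphonium ion and displaced by iodide under near-neutral conditions that leave the ketone, aryl bromide and ethers alone.

Step 9
Reactants: 17 (2-bromo-6-methoxyphenyl)[2-(2-iodoethyl)-4,6-dimethoxyphenyl]methanone
Product: 18 (2-bromo-6-methoxyphenyl)(2-ethyl-4,6-dimethoxyphenyl)methanone
Conditions: Bu3SnH (1.1 equiv), AIBN (cat.), toluene, 80 °C
Reagents that add atoms: none
Why: Radical dehalogenation, in which the stannyl radical abstracts iodine from a primary alkyl iodide far faster than bromine from an aryl bromide and the primary radical is quenched by Bu3SnH, so the ethyl group should be completed with the bromide intact.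

Step 10
Reactants: 19 4-methoxy-6-methyl-2H-pyran-2-one
Product: 20 6-(bromomethyl)-4-methoxy-2H-pyran-2-one
Conditions: NBS, (PhCO2)2 (cat.), CCl4 (or PhCF3), reflux
Reagents that add atoms: N-bromosuccinimide, O=C1CCC(=O)N1Br
Why: Wohl–Ziegler bromination, in which hydrogen abstraction from the 6-methyl group gives a radical delocalised into the pyranone while the non-polar solvent and initiator suppress ionic bromination at C3.

Step 11
Reactants: 18 (2-bromo-6-methoxyphenyl)(2-ethyl-4,6-dimethoxyphenyl)methanone; 20 6-(bromomethyl)-4-methoxy-2H-pyran-2-one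
Product: 22 6-{[2-(2-ethyl-4,6-dimethoxybenzoyl)-3-methoxyphenyl]methyl}-4-methoxy-2H-pyran-2-one, via pyranonylmethylzinc bromide 21 (not isolated)
Conditions: 20, Zn dust (activated with BrCH2CH2Br, TMSCl), THF, 0 °C → rt; then 18, Pd(OAc)2 (cat.), SPhos (cat.), THF, 50 °C
Reagents that add atoms: none
Why: Zinc inserts readily into the activated (allylic, Reformatsky-type) C–Br bond of 20, and Negishi coupling of the organozinc with the aryl bromide at a bulky biarylphosphine complex of zerovalent palladium (formed from Pd(OAc)2) should forge the aryl–CH2 bond, since organozinc halides tolerate both the hindered ketone and the lactone.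

Step 12
Reactants: 22 6-{[2-(2-ethyl-4,6-dimethoxybenzoyl)-3-methoxyphenyl]methyl}-4-methoxy-2H-pyran-2-one
Product: 23 6-{[2-(2-ethyl-4,6-dihydroxybenzoyl)-3-hydroxyphenyl]methyl}-4-hydroxy-2H-pyran-2-one
Conditions: BBr3 (excess), CH2Cl2, −78 °C → rt; then H2O
Reagents that add atoms: none
Why: Lewis acid ether cleavage, in which BBr3 binds each ether oxygen (and the pyranone carbonyl) and bromide removes the methyl groups by SN2 attack, the ring C methoxy group being a vinylogous methyl ester that should be dealkylated in the manner of BBr3 ester cleavage, so that aqueous work-up releases all four hydroxyl groups.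

Compound list
1 | 3,5-dimethoxyphenol | COc1cc(O)cc(OC)c1 | starting material
2 | 2-bromo-3,5-dimethoxyphenol | COc1cc(O)c(Br)c(OC)c1 | intermediate
3 | (2-bromo-3,5-dimethoxyphenoxy)trimethylsilane | COc1cc(O[Si](C)(C)C)c(Br)c(OC)c1 | intermediate
4 | [2,4-dimethoxy-6-(trimethylsilyloxy)phenyl]lithium (not isolated) | COc1cc(O[Si](C)(C)C)c([Li])c(OC)c1 | intermediate
5 | lithium 3,5-dimethoxy-2-(trimethylsilyl)phenoxide (not isolated) | COc1cc([O-])c([Si](C)(C)C)c(OC)c1.[Li+] | intermediate
6 | 3,5-dimethoxy-2-(trimethylsilyl)phenyl trifluoromethanesulfonate | COc1cc(OC)c([Si](C)(C)C)c(OS(=O)(=O)C(F)(F)F)c1 | intermediate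
7 | 2-bromo-6-methoxybenzoic acid | COc1cccc(Br)c1C(=O)O | starting material
8 | potassium methyl malonate (potassium 3-methoxy-3-oxopropanoate) | COC(=O)CC(=O)[O-].[K+] | starting material
9 | 2-bromo-6-methoxybenzoyl chloride (not isolated) | COc1cccc(Br)c1C(=O)Cl | intermediate
10 | 2-(2-bromo-6-methoxybenzoyl)-3-methoxy-3-oxopropanoic acid, held as its magnesium chelate (not isolated) | COC(=O)C(C(=O)O)C(=O)c1c(OC)cccc1Br | intermediate
11 | methyl 3-(2-bromo-6-methoxyphenyl)-3-oxopropanoate | COC(=O)CC(=O)c1c(OC)cccc1Br | intermediate
12 | 3,5-dimethoxybenzyne (1,2-didehydro-3,5-dimethoxybenzene, not isolated) | COC1=CC(OC)=CC#C1 | intermediate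
13 | cesium benzocyclobutenoxide: cyclobutene ring fused to ring A, its alkoxide carbon (bearing the 2-bromo-6-methoxyphenyl group) bonded to the ring A carbon next to a methoxy group and its CH(CO2Me) carbon to the other fusion carbon (not isolated) | COC(=O)C1c2cc(OC)cc(OC)c2C1([O-])c1c(OC)cccc1Br.[Cs+] | intermediate
14 | methyl 2-[2-(2-bromo-6-methoxybenzoyl)-3,5-dimethoxyphenyl]acetate | COC(=O)Cc1cc(OC)cc(OC)c1C(=O)c1c(OC)cccc1Br | intermediate
15 | 2-[2-(2-bromo-6-methoxybenzoyl)-3,5-dimethoxyphenyl]acetic acid | OC(=O)Cc1cc(OC)cc(OC)c1C(=O)c1c(OC)cccc1Br | intermediate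
16 | (2-bromo-6-methoxyphenyl)[2-(2-hydroxyethyl)-4,6-dimethoxyphenyl]methanone | OCCc1cc(OC)cc(OC)c1C(=O)c1c(OC)cccc1Br | intermediate
17 | (2-bromo-6-methoxyphenyl)[2-(2-iodoethyl)-4,6-dimethoxyphenyl]methanone | ICCc1cc(OC)cc(OC)c1C(=O)c1c(OC)cccc1Br | intermediate
18 | (2-bromo-6-methoxyphenyl)(2-ethyl-4,6-dimethoxyphenyl)methanone | CCc1cc(OC)cc(OC)c1C(=O)c1c(OC)cccc1Br | intermediate
19 | 4-methoxy-6-methyl-2H-pyran-2-one | COc1cc(C)oc(=O)c1 | starting material
20 | 6-(bromomethyl)-4-methoxy-2H-pyran-2-one | COc1cc(CBr)oc(=O)c1 | intermediate
21 | [(4-methoxy-2-oxo-2H-pyran-6-yl)methyl]zinc bromide (not isolated) | COc1cc(C[Zn]Br)oc(=O)c1 | intermediate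
22 | 6-{[2-(2-ethyl-4,6-dimethoxybenzoyl)-3-methoxyphenyl]methyl}-4-methoxy-2H-pyran-2-one | CCc1cc(OC)cc(OC)c1C(=O)c1c(OC)cccc1Cc1cc(OC)cc(=O)o1 | intermediate
23 | 6-{[2-(2-ethyl-4,6-dihydroxybenzoyl)-3-hydroxyphenyl]methyl}-4-hydroxy-2H-pyran-2-one | CCc1cc(O)cc(O)c1C(=O)c1c(O)cccc1Cc1cc(O)cc(=O)o1 | target

Total step count: 12.
Longest linear sequence: 10 steps (steps 1, 2, 3, 5, 6, 7, 8, 9, 11 and 12, from 3,5-dimethoxyphenol 1).

Steps most likely to fail

Step 5. The aryl anion may be protonated before it closes onto the shielded ketone, which would stop the sequence at plain alpha-arylation, or the enolate may add to the aryne with the wrong orientation. The fallback replaces the insertion by a Friedel–Crafts acylation; it sets out from 7, through its chloride 9, and returns to the route at 14. Commercial 3,5-dimethoxyphenylacetic acid is esterified (MeOH, cat. H2SO4, Fischer esterification) to methyl 2-(3,5-dimethoxyphenyl)acetate F1. F1 is then acylated with 9 and SnCl4 in CH2Cl2 at 0 °C. Attack is expected at C2 of F1, ortho to the acetate arm, para to one methoxy group and ortho to the other, which gives 14 directly.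

Step 11. Homocoupling may compete during zinc insertion, or transmetalation and reductive elimination beside the bulky aroyl group may be slow enough for protodezincation and reduction of the bromide to take over. The fallback reverses the polarity of the two partners; it sets out from 18 and returns at 22. Miyaura borylation of 18 (B2pin2, PdCl2(dppf), KOAc, dioxane, 90 °C) should give (2-ethyl-4,6-dimethoxyphenyl)[2-methoxy-6-(4,4,5,5-tetramethyl-1,3,2-dioxaborolan-2-yl)phenyl]methanone F2. Suzuki–Miyaura coupling of F2 with bromide 20 (Pd(PPh3)4, K3PO4, toluene, 80 °C) would then form the same aryl–CH2 bond.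

Step 12. Cleavage of the vinylogous-ester methyl group on ring C may lag behind that of the three aryl ethers, and forcing the reaction may degrade the polyphenol. The fallback carries ring C as a benzyl ether, which ionises easily under the same Lewis acid; it sets out from 18 and returns at 23.
- Commercial 4-hydroxy-6-methyl-2H-pyran-2-one is O-benzylated (BnBr, K2CO3, DMF) to 4-(benzyloxy)-6-methyl-2H-pyran-2-one F3.
- Lateral deprotonation of the 6-methyl group (LiN(SiMe3)2, THF, −78 °C) and transmetalation with ZnBr2 give {[4-(benzyloxy)-2-oxo-2H-pyran-6-yl]methyl}zinc bromide F4.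
- Negishi coupling of F4 with 18 (Pd(OAc)2, SPhos, THF, 50 °C) gives 4-(benzyloxy)-6-{[2-(2-ethyl-4,6-dimethoxybenzoyl)-3-methoxyphenyl]methyl}-2H-pyran-2-one F5.
- BBr3 in CH2Cl2 (−78 °C → rt) removes the benzyl group and the three aryl methyl groups from F5 to give 23.

Further compounds
F1 | step 5 | methyl 2-(3,5-dimethoxyphenyl)acetate | COC(=O)Cc1cc(OC)cc(OC)c1
F2 | step 11 | (2-ethyl-4,6-dimethoxyphenyl)[2-methoxy-6-(4,4,5,5-tetramethyl-1,3,2-dioxaborolan-2-yl)phenyl]methanone | CCc1cc(OC)cc(OC)c1C(=O)c1c(OC)cccc1B1OC(C)(C)C(C)(C)O1
F3 | step 12 | 4-(benzyloxy)-6-methyl-2H-pyran-2-one | Cc1cc(OCc2ccccc2)cc(=O)o1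
F4 | step 12 | {[4-(benzyloxy)-2-oxo-2H-pyran-6-yl]methyl}zinc bromide | O=c1cc(OCc2ccccc2)cc(C[Zn]Br)o1
F5 | step 12 | 4-(benzyloxy)-6-{[2-(2-ethyl-4,6-dimethoxybenzoyl)-3-methoxyphenyl]methyl}-2H-pyran-2-one | CCc1cc(OC)cc(OC)c1C(=O)c1c(OC)cccc1Cc1cc(OCc2ccccc2)cc(=O)o1
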